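## Structural features

The target is a linear diarylheptanoid in which a saturated seven-carbon chain carries ring A (4-hydroxy-3-methoxyphenyl, guaiacyl) on C1 and ring B (4-hydroxy-3,5-dimethoxyphenyl, syringyl) on C7, the rings being joined only through this chain. C3 and C5 are secondary carbinols separated by the C4 methylene; both are S, which is the anti arrangement of a 1,3-diol. The two halves differ only by the second methoxy group of ring B, so the chain is nearly C2-symmetric, and the real difficulty is to tell the two ends apart without statistical steps while fixing the absolute sense of the anti diol. The fragile sites are the two free, electron-rich phenols (air oxidation and quinone methide formation at the benzylic carbons C1 and C7, most easily at ring B). Any intermediate with a carbonyl group at C3 or C5 would also be open to retro-aldol cleavage and β-elimination. Ring B has a local mirror plane through its C1 and C4. Its C3–C4–C5 segment with three oxygen substituents is the carbon–oxygen pattern of 17, and its C2–C1–C6 segment is a 2-alkylmalonaldehyde, present in 16 as a vinylogous formamide; the key step uses this match to build ring B last.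

## Logic of the disconnections

22 from 20. The benzylic C–O bond of the ring A ether and the two acetal C–O bonds are cut. Both masks come off without touching a C–C bond or a stereocentre. This keeps the acidic phenol of ring A and the nucleophilic diol out of the basic steps before it. The forward step needs a hydrogenolysis and a hydrolysis that can share one flask.

20 from 16 and 17. The ring B bonds C2–C3 and C5–C6 are cut. The cut follows the local mirror plane of ring B, so the only element that distinguishes the two arms is made in the last C–C bond-forming step. 17 is a three-carbon ketone and 16 is a chain without ring B. The forward step must be a double condensation that beats the self-condensation of 17. The masks must resist alkoxide, and the C5 oxygen must stay masked, since a free C5 alkoxide would add to the aminomethylene carbon and close a dihydropyran.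

16 from 14 and 15. The C=C bond between the α-carbon of the aldehyde (the future C1 of ring B) and the aminomethylene carbon is cut. The α-methylene of 14 is its only acidic site, and the 1,3-dielectrophile is reduced to a plain aldehyde. The forward step must outrun aldol self-condensation of 14.

14 from 13. The C–C bond between the formyl carbon and the former terminal alkene carbon is cut. An allyl group is exactly what an allylation leaves on C5, and a one-carbon extension at its terminus gives the four-carbon arm that becomes C6, C7 and two ring carbons. The forward step is a hydroformylation that must be selective for the linear aldehyde.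

13 from 11. The two acetal C–O bonds are cut and the Si–O bond is restored. The singly silylated diol is the direct product of the second allylation, so no separate deprotection step is needed. The forward step must exchange the silyl group for the acetonide in one flask.

11 from 9. The C5–C6 bond is cut next to the C5 stereocentre. A reagent-controlled allyl addition to an aldehyde sets C5 independently of C3. Using the opposite hand of the reagent from the one that set C3 gives the anti relationship. One stereocentre and three carbons are removed. The forward step needs reagent control to dominate the weak bias of the β-silyloxy centre, and the C3 oxygen must be capped so that it cannot destroy the allylborane.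

9 from 7 from 6. The C=C bond of the first allyl group is cut with loss of its terminal carbon, and the Si–O bond is cut. The allyl group of 6 is a latent acetaldehyde unit, which makes the two allylations iterative. The oxidative cleavage must attack the alkene only, in the presence of electron-rich ring A, and must not trigger β-elimination in 9.

6 from 4. The C3–C4 bond is cut. The first reagent-controlled allylation sets C3 on an achiral aldehyde. The forward step carries the whole enantiomeric purity of the route.

4 from 3 from 2 from 1. The C1–C2 bond (a C=C bond in 3) and the O–benzyl bond are cut. This is a two-carbon homologation of an aromatic aldehyde followed by conjugate reduction, and it ends at a commodity phenol. The reduction must spare the benzyl ether and the formyl group.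

## Other disconnections considered

Alternative 1: The cut is at C1–C2 and C6–C7. It removes both benzylic carbons with their rings and leaves the C2–C6 core as the C2-symmetric bis-epoxide A1. In the forward direction A1 would be opened at one terminal carbon by the benzylic Grignard reagent A2 and at the other by A3, each under CuI catalysis, to give the bis-benzyl ether A4; hydrogenolysis would finish the synthesis.
- In its favour: both stereocentres arrive with A1 and are never touched, since the openings are SN2 reactions at primary carbons. Every operation is a standard reaction. The sequence from A1 is only three or four steps. On step count and on precedent this plan is better than the chosen one, and its stereochemical security is at least equal.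
- Against it here: the two epoxides of A1 are identical, so the first opening can be stopped at the mono-adduct only statistically, and material is lost to double opening or no opening. Electron-rich benzylic Grignard reagents such as A2 and A3 tend to homo-couple while they are formed. A1 is volatile, a double alkylating agent, and itself several steps from an achiral precursor.
- Comparison: the chosen plan needs about twice as many steps and rests on an untested ring synthesis, but it distinguishes the two ends by construction and not by statistics.

Alternative 2: The cut is the C3–O bond, together with an oxygen on C4 that is added and later removed. The C3 carbinol is traced back to the C3=C4 alkene of the racemic allylic alcohol A5, which holds only the C5 stereocentre. In the forward direction a Sharpless kinetic resolution (Ti(OiPr)4, L-(+)-diisopropyl tartrate, tBuOOH) should epoxidise the (5S) half of A5 to the erythro epoxy alcohol A6. Hydride delivery to C4 by the chelating hydride NaAlH2(OCH2CH2OMe)2 would give A4, and hydrogenolysis the target.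
- In its favour: kinetic resolution of (E)-configured secondary allylic alcohols is among the most dependable asymmetric reactions. One reagent fixes C3 relative to C5 and the absolute sense together. A5 can be assembled convergently from two arm fragments. On precedent it is better than the chosen plan, and on step count roughly equal.
- Against it: at most half of A5, which already carries both aryl arms, can become product, and the rest must be inverted or discarded. The C4 oxygen is an oxidation-state detour. The enantiomeric purity depends on stopping at the right conversion. The hydride opening must be steered to C4 and away from C3.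
- Comparison: the chosen plan makes each stereocentre once by reagent control and wastes no enantiomer, but its ring synthesis is unproven, whereas each step here has close analogy.

Alternative 3: The cut is at C3–C4 and C4–C5. It leaves C4 as malonic acid A7 and the two halves as the acyl imidazolides A8 and A9. In the forward direction the magnesium salt of A7 (formed with MgCl2 and Et3N) would be C-acylated by A8 and decarboxylate to the magnesium enolate of a β-keto acid. That enolate would be acylated by A9 and decarboxylate again to the 3,5-diketone A10, with no ring closure. An asymmetric hydrogenation of A10 with RuCl2[(S)-BINAP] should, by analogy with simple 1,3-diketones, give the anti (S,S) diol A4 in one step.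
- In its favour: it is the shortest of all the plans and mirrors the biosynthetic assembly. Both stereocentres come from a single catalytic step, against two separate allylations in the chosen plan. On step count and stereochemical economy it is better.
- Against it: the order of the two acylations is controlled only by the order of addition. The two symmetric diketones from double use of A8 or of A9 are therefore to be expected as by-products, and they differ from A10 by a single methoxy group. O-acylation and early decarboxylation to an unreactive methyl ketone compete. A10 is achiral, so the whole stereochemical burden rests on one hydrogenation, although a dialkyl 1,3-diketone with two nearly equivalent carbonyl groups is a favourable case for that reaction.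
- Comparison: the chosen plan is much longer, but the arms cannot be confused because ring B does not exist until step 11, and the diol is secured well before the uncertain step.

Key step: step 11

Remarks on the chemistry:
- The push–pull double bond of 16 and the enal double bond of 18 are drawn without a fixed geometry. They isomerise easily under the conditions and both geometries lead to the same arene.
- 8, 18 and 19 form as epimer mixtures at a carbon that later loses its stereogenicity.
- The carbinol centres are (3S,5S) in the heptane numbering and (4S,6S) in the dioxane numbering of 13 to 21, because the ranking O > C4 > outer chain carbon holds at both centres throughout.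
- Chain-length check: the former terminal alkene carbon of 13 becomes C1 of ring B; the formyl carbon from step 9 and the aminomethylene carbon from step 10 become the ring CH carbons C2 and C6. Exactly two methylene groups (C6 and C7) therefore separate C5 from ring B.
- In steps 4 and 7 the allylborane is made in the flask from the B-methoxyborane and allylmagnesium bromide; boron and the isopinocampheyl groups appear only in 5 and 10 and are removed by the oxidative work-up.
- 2 can also be bought, which would shorten the route by one step.

## Route

Step 1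
Reactants: 1 vanillin (4-hydroxy-3-methoxybenzaldehyde)
Product: 2 4-(benzyloxy)-3-methoxybenzaldehyde
Conditions: BnBr, K2CO3, DMF, rt
Reagents that add atoms: benzyl bromide, BrCc1ccccc1
Why: Williamson ether synthesis: the phenoxide formed with K2CO3 displaces bromide from the benzylic halide by SN2; the aldehyde is untouched, and the benzyl ether withstands every base, oxidant and organometallic reagent used up to step 12.

Step 2
Reactants: 2 4-(benzyloxy)-3-methoxybenzaldehyde
Product: 3 (E)-3-[4-(benzyloxy)-3-methoxyphenyl]prop-2-enal
Conditions: Ph3P=CHCHO, toluene, 90 °C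
Reagents that add atoms: (triphenylphosphoranylidene)acetaldehyde, O=CC=P(c1ccccc1)(c1ccccc1)c1ccccc1
Why: Wittig olefination with a stabilised formyl ylide should give the (E)-enal directly; the electron-rich aldehyde needs heating, and only a small excess of ylide is used to limit a second homologation of the product.

Step 3
Reactants: 3 (E)-3-[4-(benzyloxy)-3-methoxyphenyl]prop-2-enal
Product: 4 3-[4-(benzyloxy)-3-methoxyphenyl]propanal
Conditions: Hantzsch ester (diethyl 2,6-dimethyl-1,4-dihydropyridine-3,5-dicarboxylate), dibenzylammonium trifluoroacetate (cat.), THF, rt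
Reagents that add atoms: none
Why: Iminium-catalysed transfer hydrogenation (conjugate reduction): the ammonium salt turns the enal into an iminium ion that accepts hydride at the β-carbon from the dihydropyridine, so only the C=C bond is reduced and the benzyl ether and formyl group survive.

Step 4
Reactants: 4 3-[4-(benzyloxy)-3-methoxyphenyl]propanal
Product: 6 (3S)-1-[4-(benzyloxy)-3-methoxyphenyl]hex-5-en-3-ol, via borinate ester 5 (not isolated)
Conditions: (+)-Ipc2BOMe (from (−)-α-pinene), allylMgBr, Et2O, 0 °C to rt; then 4, −78 °C; then NaOH, H2O2, 0 °C to rt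
Reagents that add atoms: allylmagnesium bromide, C=CC[Mg]Br; (+)-B-methoxydiisopinocampheylborane, COB([C@H]1C[C@H]2C[C@@H]([C@@H]1C)C2(C)C)[C@H]1C[C@H]2C[C@@H]([C@@H]1C)C2(C)C
Why: Brown allylboration: allylmagnesium bromide converts the B-methoxyborane into (+)-B-allyldiisopinocampheylborane in the flask, which adds to 4 through a closed six-membered chair transition state to give 5. The isopinocampheyl groups derived from (−)-α-pinene direct the allyl group to the Re face of the aldehyde, which sets C3 as S by reagent control. Alkaline peroxide then releases the alcohol from 5, so that boron and the isopinocampheyl groups leave as borate and isopinocampheol and only the allyl group stays in 6.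

Step 5
Reactants: 6 (3S)-1-[4-(benzyloxy)-3-methoxyphenyl]hex-5-en-3-ol
Product: 7 (3S)-1-[4-(benzyloxy)-3-methoxyphenyl]-3-(triethylsilyloxy)hex-5-ene
Conditions: Et3SiCl, imidazole, CH2Cl2, 0 °C to rt
Reagents that add atoms: chlorotriethylsilane, CC[Si](Cl)(CC)CC
Why: Imidazole-promoted silylation of the secondary alcohol caps the C3 oxygen so that it can neither protonate the second allylborane nor form lactols with the aldehyde of 9; the triethylsilyl group is chosen because the mild acid of step 8 removes it.

Step 6
Reactants: 7 (3S)-1-[4-(benzyloxy)-3-methoxyphenyl]-3-(triethylsilyloxy)hex-5-ene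
Product: 9 (3S)-5-[4-(benzyloxy)-3-methoxyphenyl]-3-(triethylsilyloxy)pentanal, via vicinal diol 8 (not isolated)
Conditions: K2OsO4·2H2O (cat.), NaIO4, 2,6-lutidine, 1,4-dioxane–H2O, rt
Reagents that add atoms: osmium tetroxide, O=[Os](=O)(=O)=O
Why: Lemieux–Johnson oxidation: OsO4, generated from K2OsO4 by NaIO4 and continuously regenerated by it, dihydroxylates the terminal alkene to 8, and NaIO4 cleaves the diol so that one of the oxygens delivered by osmium becomes the carbonyl oxygen; unlike ozone this pair leaves the electron-rich ring and the benzyl ether alone, and 2,6-lutidine buffers the medium so that the β-silyloxy aldehyde does not eliminate.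

Step 7
Reactants: 9 (3S)-5-[4-(benzyloxy)-3-methoxyphenyl]-3-(triethylsilyloxy)pentanal
Product: 11 (4S,6S)-8-[4-(benzyloxy)-3-methoxyphenyl]-6-(triethylsilyloxy)oct-1-en-4-ol, via borinate ester 10 (not isolated)
Conditions: (−)-Ipc2BOMe (from (+)-α-pinene), allylMgBr, Et2O, 0 °C to rt; then 9, −78 °C; then NaOH, H2O2, 0 °C
Reagents that add atoms: allylmagnesium bromide, C=CC[Mg]Br; (−)-B-methoxydiisopinocampheylborane, COB([C@@H]1C[C@@H]2C[C@H]([C@H]1C)C2(C)C)[C@@H]1C[C@@H]2C[C@H]([C@H]1C)C2(C)C
Why: Second Brown allylboration, now with (−)-B-allyldiisopinocampheylborane made in the flask from the reagent of opposite hand, which adds to the Si face and sets the new carbinol (C5 of the heptane chain) as S and anti to C3. Reagent control should dominate the weak bias of the β-silyloxy centre, and the minor enantiomer carried from step 4 is converted mainly into a separable syn diastereomer. Cold alkaline peroxide cleaves 10 to the alcohol, borate and isopinocampheol without touching the triethylsilyl ether.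

Step 8
Reactants: 11 (4S,6S)-8-[4-(benzyloxy)-3-methoxyphenyl]-6-(triethylsilyloxy)oct-1-en-4-ol
Product: 13 (4S,6S)-4-allyl-6-{2-[4-(benzyloxy)-3-methoxyphenyl]ethyl}-2,2-dimethyl-1,3-dioxane, via free diol 12 (not isolated)
Conditions: CSA (cat.), MeOH, 0 °C to rt; concentrate; then Me2C(OMe)2, acetone, rt; Et3N
Reagents that add atoms: 2,2-dimethoxypropane, COC(C)(C)OC
Why: Acid-catalysed methanolysis removes the triethylsilyl group to give 12, and transketalisation with 2,2-dimethoxypropane closes the six-membered acetonide in the same flask; acetonides of anti-1,3-diols form readily, and this one ties up both oxygens for the basic steps 10 and 11.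

Step 9
Reactants: 13 (4S,6S)-4-allyl-6-{2-[4-(benzyloxy)-3-methoxyphenyl]ethyl}-2,2-dimethyl-1,3-dioxane
Product: 14 4-[(4S,6S)-6-{2-[4-(benzyloxy)-3-methoxyphenyl]ethyl}-2,2-dimethyl-1,3-dioxan-4-yl]butanal
Conditions: Rh(acac)(CO)2 (cat.), Xantphos, CO/H2 (1:1, 10 bar), toluene, 80 °C
Reagents that add atoms: carbon monoxide, [C-]#[O+]
Why: Rhodium-catalysed hydroformylation: the wide bite angle of Xantphos holds both phosphorus atoms equatorial in the hydride complex and steers insertion to the linear alkyl, so the formyl group should end on the terminal carbon; acetal and benzyl ether are inert.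

Step 10
Reactants: 14 4-[(4S,6S)-6-{2-[4-(benzyloxy)-3-methoxyphenyl]ethyl}-2,2-dimethyl-1,3-dioxan-4-yl]butanal; 15 tert-butoxybis(dimethylamino)methane
Product: 16 2-{2-[(4S,6S)-6-{2-[4-(benzyloxy)-3-methoxyphenyl]ethyl}-2,2-dimethyl-1,3-dioxan-4-yl]ethyl}-3-(dimethylamino)prop-2-enal
Conditions: 15 (excess), THF, 60 °C, slow addition of 14
Reagents that add atoms: none
Why: α-Aminomethylenation of an aldehyde: 15 ionises to tert-butoxide and a formamidinium ion, the enolate of 14 adds to the latter, and loss of dimethylamine gives the push–pull enaminal; slow addition of 14 to excess 15 keeps the free aldehyde concentration low and should suppress self-aldol.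

Step 11
Reactants: 16 2-{2-[(4S,6S)-6-{2-[4-(benzyloxy)-3-methoxyphenyl]ethyl}-2,2-dimethyl-1,3-dioxan-4-yl]ethyl}-3-(dimethylamino)prop-2-enal; 17 1,3-dimethoxyacetone (1,3-dimethoxypropan-2-one)
Product: 20 4-{2-[(4S,6S)-6-{2-[4-(benzyloxy)-3-methoxyphenyl]ethyl}-2,2-dimethyl-1,3-dioxan-4-yl]ethyl}-2,6-dimethoxyphenol, via open-chain keto enal 18 (not isolated), via cyclohexadienone 19 (not isolated)
Conditions: 17 (2 equiv) and KOtBu (2.5 equiv) added slowly to 16, THF–tBuOH, 0 to 50 °C, under argon; then AcOH
Reagents that add atoms: none
Why: Proposed new method: a (3+3) benzannulation in which the potassium enolate of 17 adds to the aminomethylene carbon of 16 and expels dimethylamine (vinylogous acyl substitution) to give 18, after which the second methoxy-bearing methylene is deprotonated and closes the ring onto the aldehyde carbon in a 6-exo-trig aldol addition, and loss of water gives 19, which tautomerises to the phenoxide of 20; the closest known reaction type is the base-mediated synthesis of 2,6-disubstituted phenols from 1,3-disubstituted acetones and vinamidinium salts or nitromalonaldehyde, together with the arene and pyridine syntheses from ketone enolates and vinamidinium salts. If the enolate attacks the formyl carbon first, the same ring results, because both ends of the three-carbon electrophile become ring CH groups. The ketone carbon becomes C4 with its hydroxyl, its two flanking carbons become C3 and C5 with their methoxy groups, and the chain-bearing carbon of 16 becomes C1, so the substitution pattern follows from connectivity alone and no regiochemical choice exists. No stereocentre is formed, and those on the dioxane are remote and not enolisable. The selectivity needed is cross-condensation over self-condensation of 17; it is favoured because 16 has no acidic hydrogen, is electrophilic at both ends and is present in full while 17 and the base are added slowly. Aromatisation to a phenoxide makes the last stage irreversible and should pull the reversible earlier stages forward. The acetonide and benzyl ether are stable to tert-butoxide, the masked C5 oxygen cannot add to the enaminal, and exclusion of air with an acetic acid quench protects the electron-rich phenoxide.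

Step 12
Reactants: 20 4-{2-[(4S,6S)-6-{2-[4-(benzyloxy)-3-methoxyphenyl]ethyl}-2,2-dimethyl-1,3-dioxan-4-yl]ethyl}-2,6-dimethoxyphenol
Product: 22 (3S,5S)-1-(4-hydroxy-3-methoxyphenyl)-7-(4-hydroxy-3,5-dimethoxyphenyl)heptane-3,5-diol, via bisphenol acetonide 21 (not isolated)
Conditions: H2 (1 atm), Pd/C, MeOH, rt; filter; then 1 M aq. HCl, rt
Reagents that add atoms: none
Why: Hydrogenolysis of the aryl benzyl ether over Pd/C gives 21 and toluene, and aqueous acid then hydrolyses the acetonide to the diol; neither operation touches a stereocentre, and the molecule holds no alkene and no other benzylic C–O bond.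

## Compound list

1 | vanillin (4-hydroxy-3-methoxybenzaldehyde) | COc1cc(C=O)ccc1O | starting material
2 | 4-(benzyloxy)-3-methoxybenzaldehyde | COc1cc(C=O)ccc1OCc1ccccc1 | intermediate
3 | (E)-3-[4-(benzyloxy)-3-methoxyphenyl]prop-2-enal | COc1cc(/C=C/C=O)ccc1OCc1ccccc1 | intermediate
4 | 3-[4-(benzyloxy)-3-methoxyphenyl]propanal | COc1cc(CCC=O)ccc1OCc1ccccc1 | intermediate
5 | (3S)-1-[4-(benzyloxy)-3-methoxyphenyl]hex-5-en-3-yl bis[(+)-isopinocampheyl]borinate (isopinocampheyl groups from (−)-α-pinene) | COc1cc(CC[C@H](OB([C@H]2C[C@H]3C[C@@H]([C@@H]2C)C3(C)C)[C@H]2C[C@H]3C[C@@H]([C@@H]2C)C3(C)C)CC=C)ccc1OCc1ccccc1 | intermediate (not isolated)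
6 | (3S)-1-[4-(benzyloxy)-3-methoxyphenyl]hex-5-en-3-ol | COc1cc(CC[C@H](O)CC=C)ccc1OCc1ccccc1 | intermediate
7 | (3S)-1-[4-(benzyloxy)-3-methoxyphenyl]-3-(triethylsilyloxy)hex-5-ene | COc1cc(CC[C@H](O[Si](CC)(CC)CC)CC=C)ccc1OCc1ccccc1 | intermediate
8 | (4S)-6-[4-(benzyloxy)-3-methoxyphenyl]-4-(triethylsilyloxy)hexane-1,2-diol (both C2 epimers) | COc1cc(CC[C@H](O[Si](CC)(CC)CC)CC(O)CO)ccc1OCc1ccccc1 | intermediate (not isolated)
9 | (3S)-5-[4-(benzyloxy)-3-methoxyphenyl]-3-(triethylsilyloxy)pentanal | COc1cc(CC[C@H](O[Si](CC)(CC)CC)CC=O)ccc1OCc1ccccc1 | intermediate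
10 | (4S,6S)-8-[4-(benzyloxy)-3-methoxyphenyl]-6-(triethylsilyloxy)oct-1-en-4-yl bis[(−)-isopinocampheyl]borinate (isopinocampheyl groups from (+)-α-pinene) | COc1cc(CC[C@H](O[Si](CC)(CC)CC)C[C@@H](OB([C@@H]2C[C@@H]3C[C@H]([C@H]2C)C3(C)C)[C@@H]2C[C@@H]3C[C@H]([C@H]2C)C3(C)C)CC=C)ccc1OCc1ccccc1 | intermediate (not isolated)
11 | (4S,6S)-8-[4-(benzyloxy)-3-methoxyphenyl]-6-(triethylsilyloxy)oct-1-en-4-ol | COc1cc(CC[C@H](O[Si](CC)(CC)CC)C[C@@H](O)CC=C)ccc1OCc1ccccc1 | intermediate
12 | (4S,6S)-8-[4-(benzyloxy)-3-methoxyphenyl]oct-1-ene-4,6-diol | COc1cc(CC[C@H](O)C[C@@H](O)CC=C)ccc1OCc1ccccc1 | intermediate (not isolated)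
13 | (4S,6S)-4-allyl-6-{2-[4-(benzyloxy)-3-methoxyphenyl]ethyl}-2,2-dimethyl-1,3-dioxane | COc1cc(CC[C@H](OC(C)(C)O2)C[C@@H]2CC=C)ccc1OCc1ccccc1 | intermediate
14 | 4-[(4S,6S)-6-{2-[4-(benzyloxy)-3-methoxyphenyl]ethyl}-2,2-dimethyl-1,3-dioxan-4-yl]butanal | COc1cc(CC[C@H](OC(C)(C)O2)C[C@@H]2CCCC=O)ccc1OCc1ccccc1 | intermediate
15 | tert-butoxybis(dimethylamino)methane | CN(C)C(OC(C)(C)C)N(C)C | starting material
16 | 2-{2-[(4S,6S)-6-{2-[4-(benzyloxy)-3-methoxyphenyl]ethyl}-2,2-dimethyl-1,3-dioxan-4-yl]ethyl}-3-(dimethylamino)prop-2-enal | COc1cc(CC[C@H](OC(C)(C)O2)C[C@@H]2CCC(C=O)=CN(C)C)ccc1OCc1ccccc1 | intermediate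
17 | 1,3-dimethoxyacetone (1,3-dimethoxypropan-2-one) | COCC(=O)COC | starting material
18 | 2-{2-[(4S,6S)-6-{2-[4-(benzyloxy)-3-methoxyphenyl]ethyl}-2,2-dimethyl-1,3-dioxan-4-yl]ethyl}-4,6-dimethoxy-5-oxohex-2-enal (epimers at C4 of the hexenal, alkene geometry open) | COc1cc(CC[C@H](OC(C)(C)O2)C[C@@H]2CCC(C=O)=CC(OC)C(=O)COC)ccc1OCc1ccccc1 | intermediate (not isolated)
19 | 4-{2-[(4S,6S)-6-{2-[4-(benzyloxy)-3-methoxyphenyl]ethyl}-2,2-dimethyl-1,3-dioxan-4-yl]ethyl}-2,6-dimethoxycyclohexa-2,4-dien-1-one (both C6 epimers) | COc1cc(CC[C@H](OC(C)(C)O2)C[C@@H]2CCC3=CC(OC)C(=O)C(OC)=C3)ccc1OCc1ccccc1 | intermediate (not isolated)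
20 | 4-{2-[(4S,6S)-6-{2-[4-(benzyloxy)-3-methoxyphenyl]ethyl}-2,2-dimethyl-1,3-dioxan-4-yl]ethyl}-2,6-dimethoxyphenol | COc1cc(CC[C@H](OC(C)(C)O2)C[C@@H]2CCc3cc(OC)c(O)c(OC)c3)ccc1OCc1ccccc1 | intermediate
21 | 4-{2-[(4S,6S)-6-[2-(4-hydroxy-3-methoxyphenyl)ethyl]-2,2-dimethyl-1,3-dioxan-4-yl]ethyl}-2,6-dimethoxyphenol | COc1cc(CC[C@H](OC(C)(C)O2)C[C@@H]2CCc3cc(OC)c(O)c(OC)c3)ccc1O | intermediate (not isolated)
22 | (3S,5S)-1-(4-hydroxy-3-methoxyphenyl)-7-(4-hydroxy-3,5-dimethoxyphenyl)heptane-3,5-diol | COc1cc(CC[C@H](O)C[C@@H](O)CCc2cc(OC)c(O)c(OC)c2)ccc1O | target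

## Step count and risks

Total step count: 12. Longest linear sequence: 12 steps, from 1 to 22; 15 and 17 are bought.

Step 11 (the proposed new method, least certain). The most likely failure is self-condensation of the enolate of 17 outrunning its addition to the weakly electrophilic vinylogous formamide. The sequence may also stall at the open-chain stage, because ring closure needs the less acidic methylene and the cis enal geometry. Oxidative degradation of the phenoxide on contact with air is a further risk. The fallback uses known chemistry, sets out from 13 and attaches ring B ready-made. Dihydroxylation and periodate cleavage as in step 6 would pass through 3-[(4S,6S)-6-{2-[4-(benzyloxy)-3-methoxyphenyl]ethyl}-2,2-dimethyl-1,3-dioxan-4-yl]propane-1,2-diol F1 and give 2-[(4R,6S)-6-{2-[4-(benzyloxy)-3-methoxyphenyl]ethyl}-2,2-dimethyl-1,3-dioxan-4-yl]acetaldehyde F2; the descriptor 4R reflects only a change of ranking, not of geometry. 2-(Benzyloxy)-5-bromo-1,3-dimethoxybenzene F3, from commercial 4-bromo-2,6-dimethoxyphenol with BnBr and K2CO3, would be converted with Mg in THF into [4-(benzyloxy)-3,5-dimethoxyphenyl]magnesium bromide F4. Addition of F4 to F2 at −78 °C would give 1-[4-(benzyloxy)-3,5-dimethoxyphenyl]-2-[(4S,6S)-6-{2-[4-(benzyloxy)-3-methoxyphenyl]ethyl}-2,2-dimethyl-1,3-dioxan-4-yl]ethan-1-ol F5. Hydrogenolysis (H2, Pd/C, EtOAc–AcOH) should cleave the doubly activated benzylic C–OH bond and both benzyl ethers. The fallback comes back to the route at 21, which is hydrolysed to 22 as in step 12.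

Step 10. The most likely failure is aldol self-condensation of 14 under the alkoxide released from 15 before aminomethylenation is complete. The fallback sets out from 14 and goes through an enamine. Condensation with dimethylamine (K2CO3, Et2O, 0 °C) would give (E)-4-[(4S,6S)-6-{2-[4-(benzyloxy)-3-methoxyphenyl]ethyl}-2,2-dimethyl-1,3-dioxan-4-yl]-N,N-dimethylbut-1-en-1-amine F6. Formylation with (chloromethylene)dimethyliminium chloride and Et3N in CH2Cl2 at 0 °C (a Vilsmeier–Haack formylation of an enamine) would give the vinamidinium salt [2-{2-[(4S,6S)-6-{2-[4-(benzyloxy)-3-methoxyphenyl]ethyl}-2,2-dimethyl-1,3-dioxan-4-yl]ethyl}-3-(dimethylamino)prop-2-en-1-ylidene]dimethylammonium chloride F7. Hydrolysis with aqueous K2CO3 returns to the route at 16.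

Step 9. The most likely failure is insufficient linear selectivity, or migration of the double bond toward the dioxane before CO insertion, which would give branched or chain-shifted aldehydes. The fallback sets out from 13. Cross-metathesis with acrolein (second-generation Hoveyda–Grubbs catalyst, CH2Cl2, 40 °C) would give (E)-4-[(4S,6S)-6-{2-[4-(benzyloxy)-3-methoxyphenyl]ethyl}-2,2-dimethyl-1,3-dioxan-4-yl]but-2-enal F8. Iminium-catalysed transfer hydrogenation as in step 3 returns to the route at 14.

Step 7. The most likely failure is erosion of facial selectivity, if the C3 silyloxy centre opposes the reagent, together with β-elimination of the silyloxy group from 9 during handling. The fallback sets out from 6 and replaces reagent control by chelation control. NaH and 4-methoxybenzyl chloride in DMF would give (3S)-1-[4-(benzyloxy)-3-methoxyphenyl]-3-[(4-methoxybenzyl)oxy]hex-5-ene F9. Dihydroxylation and periodate cleavage as in step 6 would pass through (4S)-6-[4-(benzyloxy)-3-methoxyphenyl]-4-[(4-methoxybenzyl)oxy]hexane-1,2-diol F10 and give (3S)-5-[4-(benzyloxy)-3-methoxyphenyl]-3-[(4-methoxybenzyl)oxy]pentanal F11. Sakurai allylation with allyltrimethylsilane and TiCl4 at −78 °C should proceed through the six-membered titanium chelate with 1,3-anti induction and give (4S,6S)-8-[4-(benzyloxy)-3-methoxyphenyl]-6-[(4-methoxybenzyl)oxy]oct-1-en-4-ol F12. Oxidative removal of the 4-methoxybenzyl group with DDQ in buffered CH2Cl2–H2O returns to the route at 12, which is converted into 13 by the acetonide formation of step 8.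

## Further compounds

F1 | step 11 | 3-[(4S,6S)-6-{2-[4-(benzyloxy)-3-methoxyphenyl]ethyl}-2,2-dimethyl-1,3-dioxan-4-yl]propane-1,2-diol (both C2 epimers) | COc1cc(CC[C@H](OC(C)(C)O2)C[C@@H]2CC(O)CO)ccc1OCc1ccccc1
F2 | step 11 | 2-[(4R,6S)-6-{2-[4-(benzyloxy)-3-methoxyphenyl]ethyl}-2,2-dimethyl-1,3-dioxan-4-yl]acetaldehyde | COc1cc(CC[C@H](OC(C)(C)O2)C[C@@H]2CC=O)ccc1OCc1ccccc1
F3 | step 11 | 2-(benzyloxy)-5-bromo-1,3-dimethoxybenzene | COc1cc(Br)cc(OC)c1OCc1ccccc1
F4 | step 11 | [4-(benzyloxy)-3,5-dimethoxyphenyl]magnesium bromide | COc1cc([Mg]Br)cc(OC)c1OCc1ccccc1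
F5 | step 11 | 1-[4-(benzyloxy)-3,5-dimethoxyphenyl]-2-[(4S,6S)-6-{2-[4-(benzyloxy)-3-methoxyphenyl]ethyl}-2,2-dimethyl-1,3-dioxan-4-yl]ethan-1-ol (both carbinol epimers) | COc1cc(CC[C@H](OC(C)(C)O2)C[C@@H]2CC(O)c2cc(OC)c(OCc3ccccc3)c(OC)c2)ccc1OCc1ccccc1
F6 | step 10 | (E)-4-[(4S,6S)-6-{2-[4-(benzyloxy)-3-methoxyphenyl]ethyl}-2,2-dimethyl-1,3-dioxan-4-yl]-N,N-dimethylbut-1-en-1-amine | COc1cc(CC[C@H](OC(C)(C)O2)C[C@@H]2CC/C=C/N(C)C)ccc1OCc1ccccc1
F7 | step 10 | [2-{2-[(4S,6S)-6-{2-[4-(benzyloxy)-3-methoxyphenyl]ethyl}-2,2-dimethyl-1,3-dioxan-4-yl]ethyl}-3-(dimethylamino)prop-2-en-1-ylidene]dimethylammonium chloride | COc1cc(CC[C@H](OC(C)(C)O2)C[C@@H]2CCC(C=[N+](C)C)=CN(C)C)ccc1OCc1ccccc1.[Cl-]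
F8 | step 9 | (E)-4-[(4S,6S)-6-{2-[4-(benzyloxy)-3-methoxyphenyl]ethyl}-2,2-dimethyl-1,3-dioxan-4-yl]but-2-enal | COc1cc(CC[C@H](OC(C)(C)O2)C[C@@H]2C/C=C/C=O)ccc1OCc1ccccc1
F9 | step 7 | (3S)-1-[4-(benzyloxy)-3-methoxyphenyl]-3-[(4-methoxybenzyl)oxy]hex-5-ene | COc1cc(CC[C@H](OCc2ccc(OC)cc2)CC=C)ccc1OCc1ccccc1
F10 | step 7 | (4S)-6-[4-(benzyloxy)-3-methoxyphenyl]-4-[(4-methoxybenzyl)oxy]hexane-1,2-diol (both C2 epimers) | COc1cc(CC[C@H](OCc2ccc(OC)cc2)CC(O)CO)ccc1OCc1ccccc1
F11 | step 7 | (3S)-5-[4-(benzyloxy)-3-methoxyphenyl]-3-[(4-methoxybenzyl)oxy]pentanal | COc1cc(CC[C@H](OCc2ccc(OC)cc2)CC=O)ccc1OCc1ccccc1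
F12 | step 7 | (4S,6S)-8-[4-(benzyloxy)-3-methoxyphenyl]-6-[(4-methoxybenzyl)oxy]oct-1-en-4-ol | COc1cc(CC[C@H](OCc2ccc(OC)cc2)C[C@@H](O)CC=C)ccc1OCc1ccccc1
A1 | alternative 1 | (2R,4R)-1,2:4,5-diepoxypentane | C1O[C@@H]1C[C@@H]1CO1
A2 | alternative 1 | [4-(benzyloxy)-3-methoxybenzyl]magnesium chloride | COc1cc(C[Mg]Cl)ccc1OCc1ccccc1
A3 | alternative 1 | [4-(benzyloxy)-3,5-dimethoxybenzyl]magnesium chloride | COc1cc(C[Mg]Cl)cc(OC)c1OCc1ccccc1
A4 | alternative 1 | (3S,5S)-1-[4-(benzyloxy)-3-methoxyphenyl]-7-[4-(benzyloxy)-3,5-dimethoxyphenyl]heptane-3,5-diol | COc1cc(CC[C@H](O)C[C@@H](O)CCc2cc(OC)c(OCc3ccccc3)c(OC)c2)ccc1OCc1ccccc1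
A5 | alternative 2 | racemic (E)-1-[4-(benzyloxy)-3-methoxyphenyl]-7-[4-(benzyloxy)-3,5-dimethoxyphenyl]hept-3-en-5-ol | COc1cc(CC/C=C/C(O)CCc2cc(OC)c(OCc3ccccc3)c(OC)c2)ccc1OCc1ccccc1
A6 | alternative 2 | (3S,4S,5S)-3,4-epoxy-1-[4-(benzyloxy)-3-methoxyphenyl]-7-[4-(benzyloxy)-3,5-dimethoxyphenyl]heptan-5-ol | COc1cc(CC[C@@H]2O[C@H]2[C@@H](O)CCc2cc(OC)c(OCc3ccccc3)c(OC)c2)ccc1OCc1ccccc1
A7 | alternative 3 | malonic acid | OC(=O)CC(=O)O
A8 | alternative 3 | 3-[4-(benzyloxy)-3-methoxyphenyl]-1-(1H-imidazol-1-yl)propan-1-one | COc1cc(CCC(=O)n2ccnc2)ccc1OCc1ccccc1
A9 | alternative 3 | 3-[4-(benzyloxy)-3,5-dimethoxyphenyl]-1-(1H-imidazol-1-yl)propan-1-one | COc1cc(CCC(=O)n2ccnc2)cc(OC)c1OCc1ccccc1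
A10 | alternative 3 | 1-[4-(benzyloxy)-3-methoxyphenyl]-7-[4-(benzyloxy)-3,5-dimethoxyphenyl]heptane-3,5-dione | COc1cc(CCC(=O)CC(=O)CCc2cc(OC)c(OCc3ccccc3)c(OC)c2)ccc1OCc1ccccc1
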